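Lignan numbering (C7', C8', C9', O4, O5; ring A = benzodioxane arene, ring B = guaiacyl ring) is used beside the systematic names. The target is compound 16; the key step converts diol 4 into benzodioxane 5.

## The problem

(7'S,8'S)-Nocomtal (16) is a 1,4-benzodioxane neolignan in which O4 of ring A, the oxygen next to the C3 methoxy group, carries C8', and O5 carries the benzylic carbon C7'. The dioxane ring must therefore be fused to ring A in one fixed sense, and the two ring oxygens cannot be treated as equivalent. The two stereocentres are adjacent and trans (aryl on C7', hydroxymethyl on C8'). C8' is an ordinary ether carbon that nothing in the molecule can correct once it is set. C7' is a para-oxybenzylic ether that can ionise, so it can be placed under the control of C8', the diequatorial trans isomer being the stable one. The absolute problem thus reduces to C8'. Three groups limit the reagents: the E-enal on ring A (electrophilic, reducible, base-sensitive), the free para-phenol of ring B (once deprotonated it can open the C7'–O5 bond through a quinone methide), and the primary alcohol C9'–OH. The feature that invites a catalytic solution is this: with the ring B aryl group removed, C7' is an O–CH2 arm identical to the C9'H2–O arm. C8' is then the prochiral centre of a 2-aryloxypropane-1,3-diol, and a bromide at C5 of ring A lets one of the two enantiotopic oxygens close the dioxane ring.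

## Retrosynthesis

**16 ⇐ 15 ⇐ 14.** The enal is the most fragile function and is removed first, by cutting its Cα=Cβ bond. This leads through silyl ether 15 to aldehyde 14 and a two-carbon formyl ylide. A cut at the aryl–Cβ bond (Heck-type) would need a second halide on ring A, which would compete with the C5 bromide reserved for ring closure. The ring B phenol stays silylated until the last step, so that no base meets a free para-hydroxybenzylic ether. The forward reaction must stop after one homologation and give the E alkene.

**14 ⇐ 13 ⇐ 12.** The formyl group is traced to the benzylic alcohol of diol 13, and 13 to ester 12, in which C1 of ring A is a methyl ester and O9' a pivalate. One hydride reduction removes both acyl groups. An ester is chosen as the ring A spectator because it survives bromine atoms, organozinc reagents and palladium with base; an aldehyde or its acetal would not survive the bromination. The forward oxidation must distinguish the benzylic from the saturated primary alcohol.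

**12 ⇐ 9 + 8 (through 10 and 11).** The C7'–aryl bond is cut. Cutting C7'–O5 instead would reopen the ring made in the key step. The chosen cut makes ring B the arylzinc bromide 11, prepared through aryllithium 10 from silyl ether 8 (one step from bromophenol 7). C7' becomes the oxocarbenium ion of bromo ether 9. The zinc position fixes the ring B regiochemistry, and organozincs tolerate both esters. The forward reaction must deliver the aryl group trans to C9'; the pivalate on O9' is placed to bridge the cation from the C9' face.

**9 ⇐ 6 ⇐ 5.** The C7'–Br bond is traced to a C7'–H bond of pivalate 6, and 6 to alcohol 5. A pivalate rather than an acetate is chosen for three reasons: its bulk and inductive pull disfavour hydrogen abstraction at C8', it participates in the substitution, and it is inert to arylzinc reagents. The forward bromination must select the secondary C7'–H over the tertiary C8'–H. This is the least secure transformation of the plan and is given a fallback.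

**5 ⇐ 4.** The C5–O5 bond is cut, which opens the dioxane ring and removes the only stereocentre: 4 is achiral. No other cut of the benzodioxane does this. The forward reaction asks a chiral palladium catalyst to choose one of two enantiotopic hydroxymethyl groups, on a substrate class for which this reaction is established.

**4 ⇐ 3 ⇐ 1 + 2.** The O4–C8' bond is cut. Phenol 1 already carries the C5 bromide, the C3 methoxy group and the ester, so the ring A regiochemistry is bought, not made. Alcohol 2 supplies C7', C8' and C9' with both arms masked identically as a benzylidene acetal. The forward steps are a Mitsunobu etherification of a hindered but acidic phenol and an acetal hydrolysis.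

## Roads not taken

**Alternative 1:** The cut removes O4–C8' and C7'–C8' together and returns phenol 1, ethyl diazoacetate A1 and 4-(benzyloxy)-3-methoxybenzaldehyde A2. In the forward step a rhodium carbenoid from A1 would be captured by the phenol oxygen of 1 as an oxonium ylide. A chiral phosphoric acid would steer the ylide onto A2 before proton transfer, giving the threo aryloxy hydroxy ester A3 with both stereocentres and the C5 bromide in place. Closure of C7'–OH onto C5 and adjustment of the esters would follow.
- Merits: three commercial pieces, two bonds and both stereocentres in one operation. On paper the route is some four steps shorter than the chosen one and needs no C–H functionalisation.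
- Weak points: an acceptor-only carbenoid with a phenol favours plain O–H insertion by fast 1,2-proton shift. The trapping variant is reliable mainly for stabilised aryl diazoacetates and strongly electrophilic acceptors, whereas A2 is an electron-rich, deactivated aldehyde and 1 is a hindered, acidic phenol. Diastereo- and enantiocontrol would both rest on the catalyst with no help from the substrate. A3 is a β-hydroxy ester that can undergo retro-aldol cleavage under the basic C–O coupling.
- Comparison: this road is clearly better in brevity and convergence. The chosen plan sets against it a stereo-defining step within a demonstrated substrate class, paid for with a longer sequence.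

**Alternative 2:** The cut is a [2+2] disconnection of an oxetane, O–C9' and C7'–C8', returning 4-formyl-2-methoxyphenyl acetate A4 and the ring A aryl vinyl ether A5. The forward step is a Paternò–Büchi reaction: the triplet aldehyde adds with its oxygen to the CH2 terminus, giving the 2-aryl-3-aryloxyoxetane A6. After removal of the methoxymethyl group, O5 would open the strained ring at benzylic C7', forming the dioxane and releasing C9'–OH.
- Merits: the regiochemistry expected for enol ethers is the one needed. The ring expansion is driven by strain and gives the trans dioxane under thermodynamic control whatever the C7' configuration of A6. C7' receives its aryl group without any C–H functionalisation, and in that respect this road is better than the chosen plan.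
- Weak points: A6 is racemic at C8', and no reliable absolute control exists for this photoreaction, so a resolution would discard half the material. Electron-rich aryl aldehydes have low-lying π,π* triplets and react inefficiently. The hindered vinyl ether A5 must itself be made.
- Comparison: the chosen plan sets catalytic enantiocontrol at C8' against this, and accepts a less gentle arylation at C7'.

**Alternative 3:** Both aryl C–O bonds are cut, returning the threo diol A8 (from asymmetric dihydroxylation of cinnamate A7) and 3-bromo-4-fluoro-5-methoxybenzaldehyde A9. In the forward step the C8' hydroxyl would displace fluoride at C4 para to the formyl group, and a copper-catalysed coupling of the C7' hydroxyl with the C5 bromide would close the ring to the trans benzodioxane A10, with retention at both centres.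
- Merits: asymmetric dihydroxylation of a cinnamate is among the most reliable sources of two adjacent stereocentres, and threo goes to trans directly. The ring A aldehyde is ready for olefination, and the route would be three or four steps shorter. In stereochemical reliability and step economy this road is better than the chosen plan.
- Weak points: the regiochemistry rests on a choice between two secondary hydroxyls of A8 in the substitution step, which cannot be presumed clean. The α-aryloxy ester A10 and its precursors hold C8' next to a carbonyl group with a β-oxygen, so the carbonate bases and heat of both arylations invite epimerisation, β-elimination and retro-aldol cleavage. The fluoride of A9 is flanked by methoxy and bromine. A9 is not a stock compound, and the C9' ester must later be reduced beside an aldehyde.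
- Comparison: the chosen plan sets against it a regiochemistry fixed before any ring is formed and a C8' that is never enolisable. It pays with a longer sequence and the uncertain bromination at C7'.

Key step: step 3

Assumption: the (R) enantiomer of the spiro ligand SDP(O), 7-(diphenylphosphino)-7'-(diphenylphosphoryl)-1,1'-spirobiindane, is taken to deliver (S)-5; if the sense of induction is the opposite, the (S) ligand is used and nothing else changes.

Assumption: commercial 2 is mainly the cis isomer; its relative configuration is without consequence because C8' is not a stereocentre in 4.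

## Route

Step 1
Reactants: 1 methyl 3-bromo-4-hydroxy-5-methoxybenzoate; 2 2-phenyl-1,3-dioxan-5-ol
Product: 3 methyl 3-bromo-5-methoxy-4-[(2-phenyl-1,3-dioxan-5-yl)oxy]benzoate
Conditions: PPh3, DIAD, THF, 0 → 45 °C
Reagents that add atoms: none
Why: Mitsunobu etherification; the phenol is acidic enough (para ester, ortho bromide) to protonate the betaine, and the secondary carbinol is displaced with inversion at a centre that is no longer stereogenic after step 2.

Step 2
Reactants: 3 methyl 3-bromo-5-methoxy-4-[(2-phenyl-1,3-dioxan-5-yl)oxy]benzoate
Product: 4 methyl 3-bromo-4-[(1,3-dihydroxypropan-2-yl)oxy]-5-methoxybenzoate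
Conditions: 2 M HCl, THF, rt
Reagents that add atoms: none
Why: Acid hydrolysis of a benzylidene acetal; aryl ether, aryl bromide and methyl ester are stable to dilute acid at room temperature, and the product is achiral with two enantiotopic hydroxymethyl arms.

Step 3
Reactants: 4 methyl 3-bromo-4-[(1,3-dihydroxypropan-2-yl)oxy]-5-methoxybenzoate
Product: 5 methyl (2S)-2-(hydroxymethyl)-8-methoxy-2,3-dihydro-1,4-benzodioxine-6-carboxylate
Conditions: Pd(OAc)2 (5 mol %), (R)-SDP(O) (6 mol %), K3PO4, toluene, 60 °C
Reagents that add atoms: none
Why: Pd(OAc)2 is reduced in the flask to zerovalent palladium carrying the hemilabile P,O-ligand, which adds oxidatively to the C5–Br bond of 4 to give an aryl bromide complex of divalent palladium. Phosphate-assisted exchange of bromide for one of the two hydroxymethyl oxygens gives a seven-membered aryl(alkoxo)palladacycle, and C–O reductive elimination forms the C5–O5 bond and returns zerovalent palladium. The closest known reaction type is the palladium-catalysed enantioselective desymmetrising O-arylation of 2-(2-haloaryloxy)propane-1,3-diols to 2-hydroxymethyl-1,4-benzodioxanes, and 4 belongs to that substrate class. The 1,4-dioxane ring closes in a 6-exo sense at the aryl carbon by reductive elimination from the palladacycle; no other ring size competes because the second arm is identical. The new stereocentre C8' takes no part in bond making; its configuration follows from which enantiotopic arm is bound to palladium, and the chiral spiro ligand alone decides this (catalyst control), the arm left over becoming C9'H2OH. The step needs enantiotopic group selection and needs C–O reductive elimination to outrun β-hydride elimination of the palladium alkoxide; the symmetry of the diol secures the first, since the two pathways differ only in their fit to the ligand pocket, and the short tether that holds the alkoxide cis to the aryl group secures the second. The position of the bromide, already present in commercial 1, fixes the regiochemistry on ring A, and the meta ester eases oxidative addition without entering the reaction.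

Step 4
Reactants: 5 methyl (2S)-2-(hydroxymethyl)-8-methoxy-2,3-dihydro-1,4-benzodioxine-6-carboxylate
Product: 6 methyl (2R)-2-[(2,2-dimethylpropanoyloxy)methyl]-8-methoxy-2,3-dihydro-1,4-benzodioxine-6-carboxylate
Conditions: PivCl, pyridine, DMAP (cat.), CH2Cl2, 0 °C → rt
Reagents that add atoms: pivaloyl chloride, CC(C)(C)C(Cl)=O
Why: Acylation of a primary alcohol; the geometry at C8' is unchanged (the descriptor becomes R only because the acyloxymethyl arm now outranks C7'), and the pivalate later shields C8'–H, participates at C7' and resists the arylzinc.

Step 5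
Reactants: 7 4-bromo-2-methoxyphenol
Product: 8 (4-bromo-2-methoxyphenoxy)(tert-butyl)dimethylsilane
Conditions: TBSCl, imidazole, DMF, rt
Reagents that add atoms: tert-butyldimethylsilyl chloride, CC(C)(C)[Si](C)(C)Cl
Why: Silylation of a phenol; the aryl silyl ether tolerates n-BuLi at low temperature, zinc halide, hydride, MnO2 and the ylide, and is removed by fluoride at the end.

Step 6
Reactants: 6 methyl (2R)-2-[(2,2-dimethylpropanoyloxy)methyl]-8-methoxy-2,3-dihydro-1,4-benzodioxine-6-carboxylate
Product: 9 methyl (2S)-3-bromo-2-[(2,2-dimethylpropanoyloxy)methyl]-8-methoxy-2,3-dihydro-1,4-benzodioxine-6-carboxylate (mixture of C7' epimers)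
Conditions: NBS (1.05 equiv), AIBN (cat.), PhCF3, 75 °C; filtered, concentrated, used at once
Reagents that add atoms: N-bromosuccinimide, O=C1CCC(=O)N1Br
Why: Radical bromination of an ether O–CH2, as known for 1,4-benzodioxane itself; the bromine atom should prefer the secondary C7'–H (two hydrogens, one β-oxygen, unhindered) over the tertiary C8'–H, which has two β-oxygens and the bulky pivaloyloxymethyl group beside it, while the ester keeps ring A out of electrophilic bromination. The configuration at C7' is of no consequence because it is lost in the oxocarbenium ion of step 7.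

Step 7
Reactants: 9 methyl (2S)-3-bromo-2-[(2,2-dimethylpropanoyloxy)methyl]-8-methoxy-2,3-dihydro-1,4-benzodioxine-6-carboxylate; 8 (4-bromo-2-methoxyphenoxy)(tert-butyl)dimethylsilane
Product: 12 methyl (2S,3S)-3-{4-[(tert-butyldimethylsilyl)oxy]-3-methoxyphenyl}-2-[(2,2-dimethylpropanoyloxy)methyl]-8-methoxy-2,3-dihydro-1,4-benzodioxine-6-carboxylate, via aryllithium 10 (not isolated), via arylzinc bromide 11 (not isolated)
Conditions: 8, n-BuLi, toluene/n-Bu2O, −20 °C; ZnBr2 in n-Bu2O, 0 °C; then 9 in toluene, 25 → 80 °C
Reagents that add atoms: none
Why: Substitution of an α-bromo ether by an arylzinc through an oxocarbenium ion, the reaction type used for 1,2-trans C-aryl glycosides from acylated glycosyl bromides. ZnBr2 ionises C7'–Br, the pivalate carbonyl bridges from the C9' face as a six-membered acyloxonium ion, and the aryl group enters from the opposite face, so C7' is set S, trans to C8'. The para-silyloxybenzylic C7'–O5 bond can re-ionise under the Lewis acid, which also lets the diequatorial trans isomer accumulate.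

Step 8
Reactants: 12 methyl (2S,3S)-3-{4-[(tert-butyldimethylsilyl)oxy]-3-methoxyphenyl}-2-[(2,2-dimethylpropanoyloxy)methyl]-8-methoxy-2,3-dihydro-1,4-benzodioxine-6-carboxylate
Product: 13 [(2S,3S)-3-{4-[(tert-butyldimethylsilyl)oxy]-3-methoxyphenyl}-8-methoxy-2,3-dihydro-1,4-benzodioxine-2,6-diyl]dimethanol
Conditions: i-Bu2AlH (excess), CH2Cl2, −78 → 0 °C; aqueous potassium sodium tartrate
Reagents that add atoms: none
Why: Hydride reduction of both esters; the benzoate gives the benzylic alcohol and the pivalate is cleaved to the C9' alcohol in the same operation, while the aryl silyl ether and the ring ethers are inert.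

Step 9
Reactants: 13 [(2S,3S)-3-{4-[(tert-butyldimethylsilyl)oxy]-3-methoxyphenyl}-8-methoxy-2,3-dihydro-1,4-benzodioxine-2,6-diyl]dimethanol
Product: 14 (2S,3S)-3-{4-[(tert-butyldimethylsilyl)oxy]-3-methoxyphenyl}-2-(hydroxymethyl)-8-methoxy-2,3-dihydro-1,4-benzodioxine-6-carbaldehyde
Conditions: MnO2 (activated), CH2Cl2, rt
Reagents that add atoms: none
Why: MnO2 oxidises benzylic alcohols selectively and leaves the saturated primary C9'–OH untouched.

Step 10
Reactants: 14 (2S,3S)-3-{4-[(tert-butyldimethylsilyl)oxy]-3-methoxyphenyl}-2-(hydroxymethyl)-8-methoxy-2,3-dihydro-1,4-benzodioxine-6-carbaldehyde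
Product: 15 (2E)-3-[(2S,3S)-3-{4-[(tert-butyldimethylsilyl)oxy]-3-methoxyphenyl}-2-(hydroxymethyl)-8-methoxy-2,3-dihydro-1,4-benzodioxin-6-yl]prop-2-enal
Conditions: Ph3P=CHCHO, toluene, 80 °C
Reagents that add atoms: (triphenylphosphoranylidene)acetaldehyde, O=CC=P(c1ccccc1)(c1ccccc1)c1ccccc1
Why: Wittig olefination with the stabilised formylmethylene ylide, which is E-selective; a small excess and moderate temperature should hold it at one homologation, and the free C9'–OH does not interfere.

Step 11
Reactants: 15 (2E)-3-[(2S,3S)-3-{4-[(tert-butyldimethylsilyl)oxy]-3-methoxyphenyl}-2-(hydroxymethyl)-8-methoxy-2,3-dihydro-1,4-benzodioxin-6-yl]prop-2-enal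
Product: 16 (2E)-3-[(2S,3S)-3-(4-hydroxy-3-methoxyphenyl)-2-(hydroxymethyl)-8-methoxy-2,3-dihydro-1,4-benzodioxin-6-yl]prop-2-enal, (7'S,8'S)-nocomtal
Conditions: n-Bu4NF, AcOH, THF, 0 °C
Reagents that add atoms: none
Why: Fluoride cleavage of an aryl silyl ether; acetic acid buffers the phenoxide so that neither the enal nor the para-hydroxybenzylic C7'–O5 bond is exposed to base, and C7' would in any case return to the stable trans arrangement.

## Compound list

1 | methyl 3-bromo-4-hydroxy-5-methoxybenzoate | COC(=O)c1cc(Br)c(O)c(OC)c1 | starting material
2 | 2-phenyl-1,3-dioxan-5-ol (either diastereomer; both centres cease to be stereogenic in step 2) | OC1COC(c2ccccc2)OC1 | starting material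
3 | methyl 3-bromo-5-methoxy-4-[(2-phenyl-1,3-dioxan-5-yl)oxy]benzoate | COC(=O)c1cc(Br)c(OC2COC(c3ccccc3)OC2)c(OC)c1 | intermediate
4 | methyl 3-bromo-4-[(1,3-dihydroxypropan-2-yl)oxy]-5-methoxybenzoate | COC(=O)c1cc(Br)c(OC(CO)CO)c(OC)c1 | intermediate
5 | methyl (2S)-2-(hydroxymethyl)-8-methoxy-2,3-dihydro-1,4-benzodioxine-6-carboxylate | C1Oc2cc(C(=O)OC)cc(OC)c2O[C@H]1CO | intermediate
6 | methyl (2R)-2-[(2,2-dimethylpropanoyloxy)methyl]-8-methoxy-2,3-dihydro-1,4-benzodioxine-6-carboxylate | C1Oc2cc(C(=O)OC)cc(OC)c2O[C@H]1COC(=O)C(C)(C)C | intermediate
7 | 4-bromo-2-methoxyphenol | COc1cc(Br)ccc1O | starting material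
8 | (4-bromo-2-methoxyphenoxy)(tert-butyl)dimethylsilane | COc1cc(Br)ccc1O[Si](C)(C)C(C)(C)C | intermediate
9 | methyl (2S)-3-bromo-2-[(2,2-dimethylpropanoyloxy)methyl]-8-methoxy-2,3-dihydro-1,4-benzodioxine-6-carboxylate, C7' epimers | BrC1Oc2cc(C(=O)OC)cc(OC)c2O[C@H]1COC(=O)C(C)(C)C | intermediate
10 | {4-[(tert-butyldimethylsilyl)oxy]-3-methoxyphenyl}lithium | [Li]c1ccc(O[Si](C)(C)C(C)(C)C)c(OC)c1 | intermediate (not isolated)
11 | {4-[(tert-butyldimethylsilyl)oxy]-3-methoxyphenyl}zinc bromide | Br[Zn]c1ccc(O[Si](C)(C)C(C)(C)C)c(OC)c1 | intermediate (not isolated)
12 | methyl (2S,3S)-3-{4-[(tert-butyldimethylsilyl)oxy]-3-methoxyphenyl}-2-[(2,2-dimethylpropanoyloxy)methyl]-8-methoxy-2,3-dihydro-1,4-benzodioxine-6-carboxylate | COc1cc([C@@H]2Oc3cc(C(=O)OC)cc(OC)c3O[C@H]2COC(=O)C(C)(C)C)ccc1O[Si](C)(C)C(C)(C)C | intermediate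
13 | [(2S,3S)-3-{4-[(tert-butyldimethylsilyl)oxy]-3-methoxyphenyl}-8-methoxy-2,3-dihydro-1,4-benzodioxine-2,6-diyl]dimethanol | COc1cc([C@@H]2Oc3cc(CO)cc(OC)c3O[C@H]2CO)ccc1O[Si](C)(C)C(C)(C)C | intermediate
14 | (2S,3S)-3-{4-[(tert-butyldimethylsilyl)oxy]-3-methoxyphenyl}-2-(hydroxymethyl)-8-methoxy-2,3-dihydro-1,4-benzodioxine-6-carbaldehyde | COc1cc([C@@H]2Oc3cc(C=O)cc(OC)c3O[C@H]2CO)ccc1O[Si](C)(C)C(C)(C)C | intermediate
15 | (2E)-3-[(2S,3S)-3-{4-[(tert-butyldimethylsilyl)oxy]-3-methoxyphenyl}-2-(hydroxymethyl)-8-methoxy-2,3-dihydro-1,4-benzodioxin-6-yl]prop-2-enal | COc1cc([C@@H]2Oc3cc(/C=C/C=O)cc(OC)c3O[C@H]2CO)ccc1O[Si](C)(C)C(C)(C)C | intermediate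
16 | (2E)-3-[(2S,3S)-3-(4-hydroxy-3-methoxyphenyl)-2-(hydroxymethyl)-8-methoxy-2,3-dihydro-1,4-benzodioxin-6-yl]prop-2-enal, (7'S,8'S)-nocomtal | COc1cc([C@@H]2Oc3cc(/C=C/C=O)cc(OC)c3O[C@H]2CO)ccc1O | target

## Step count and risks

Total step count: 11. Longest linear sequence: 10 steps (1 → 16 through steps 1–4 and 6–11); step 5 is a one-step side branch.

**Step 3 (key step).** The most likely failure is incomplete discrimination between the two hydroxymethyl arms, or slow turnover. The aryloxy oxygen of 4 is flanked by a methoxy group, which changes how the side chain sits over the metal compared with simpler members of the class. β-Hydride elimination of the palladium alkoxide with loss of the bromide may also compete. The fallback takes C8' from the chiral pool, sets out from 1 and returns at 5: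
- (S)-3-(benzyloxy)propane-1,2-diol F1 is silylated at the primary hydroxyl (TBSCl, imidazole) to (R)-1-(benzyloxy)-3-[(tert-butyldimethylsilyl)oxy]propan-2-ol F2.
- Mitsunobu coupling of F2 with 1 inverts the carbinol centre and gives methyl 4-{[(2S)-1-(benzyloxy)-3-[(tert-butyldimethylsilyl)oxy]propan-2-yl]oxy}-3-bromo-5-methoxybenzoate F3.
- n-Bu4NF frees the primary alcohol, methyl 4-{[(2R)-1-(benzyloxy)-3-hydroxypropan-2-yl]oxy}-3-bromo-5-methoxybenzoate F4.
- Ring closure of F4 with an achiral catalyst (Pd(OAc)2, 2-(di-tert-butylphosphino)-1,1'-binaphthyl, Cs2CO3, toluene) gives methyl (2S)-2-[(benzyloxy)methyl]-8-methoxy-2,3-dihydro-1,4-benzodioxine-6-carboxylate F5.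
- Hydrogenolysis (H2, palladium on carbon) gives 5. The C5–O5 bond is still made by palladium, but no enantioselection is asked of it.

**Step 6.** Hydrogen abstraction at the tertiary C8'–H may compete with abstraction at C7', which would erode the configuration at C8'. Loss of HBr across C7'–C8' would give the achiral enol ether, followed by further bromination. Ring bromination is a lesser risk. The fallback avoids the bromo ether: it sets out from 6 and 8 and returns at 12 by direct C–H arylation under decatungstate hydrogen-atom transfer with nickel catalysis ((n-Bu4N)4[W10O32], NiBr2·glyme, 4,4'-di-tert-butyl-2,2'-bipyridine, K3PO4, MeCN, 390 nm light). This is a known arylation of cyclic ether O–CH2 groups whose abstracting agent is more sensitive to steric and polar deactivation than a bromine atom. It makes no new compound.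

**Step 7.** The oxocarbenium ion may lose the C8' proton faster than it accepts the aryl group, and facial selectivity may be poor if the six-membered acyloxonium bridge is weaker than the five-membered one of the glycosyl case. The fallback changes the mechanism from ionic to radical: it sets out from 9 and 11 and returns at 12 by a nickel-catalysed Negishi coupling of the α-bromo ether (Ni(cod)2, 4,4',4''-tri-tert-butyl-2,2':6',2''-terpyridine, DMF, rt), as known for glycosyl bromides with arylzinc reagents. No cation is formed, and the aryl group is expected on the face away from the C8' substituent. It makes no new compound.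

**Step 10.** A second olefination of the product enal may give a dienal, and the electron-rich aldehyde may react slowly. The fallback sets out from 14 and returns at 15 in three steps:
- Horner–Wadsworth–Emmons reaction with triethyl phosphonoacetate (LiCl, DBU, MeCN) gives ethyl (2E)-3-[(2S,3S)-3-{4-[(tert-butyldimethylsilyl)oxy]-3-methoxyphenyl}-2-(hydroxymethyl)-8-methoxy-2,3-dihydro-1,4-benzodioxin-6-yl]prop-2-enoate F6.
- i-Bu2AlH reduces F6 to the allylic alcohol (2E)-3-[(2S,3S)-3-{4-[(tert-butyldimethylsilyl)oxy]-3-methoxyphenyl}-2-(hydroxymethyl)-8-methoxy-2,3-dihydro-1,4-benzodioxin-6-yl]prop-2-en-1-ol F7.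
- MnO2 oxidises the allylic alcohol selectively to 15.

**Step 1.** The Mitsunobu coupling of an ortho,ortho'-disubstituted phenol with a secondary alcohol may be slow, with alkylation of the hydrazide competing. The fallback sets out from 1 and returns at 4, bypassing 3:
- Alkylation of 1 with diethyl bromomalonate (K2CO3, acetone) gives diethyl 2-[2-bromo-6-methoxy-4-(methoxycarbonyl)phenoxy]propanedioate F8.
- NaBH4 in THF/MeOH at 0 °C reduces the activated malonate esters to diol 4 and leaves the benzoate.

## Further compounds

F1 | step 3 | (S)-3-(benzyloxy)propane-1,2-diol | O[C@@H](CO)COCc1ccccc1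
F2 | step 3 | (R)-1-(benzyloxy)-3-[(tert-butyldimethylsilyl)oxy]propan-2-ol | O[C@@H](CO[Si](C)(C)C(C)(C)C)COCc1ccccc1
F3 | step 3 | methyl 4-{[(2S)-1-(benzyloxy)-3-[(tert-butyldimethylsilyl)oxy]propan-2-yl]oxy}-3-bromo-5-methoxybenzoate | COC(=O)c1cc(Br)c(O[C@H](CO[Si](C)(C)C(C)(C)C)COCc2ccccc2)c(OC)c1
F4 | step 3 | methyl 4-{[(2R)-1-(benzyloxy)-3-hydroxypropan-2-yl]oxy}-3-bromo-5-methoxybenzoate | COC(=O)c1cc(Br)c(O[C@H](CO)COCc2ccccc2)c(OC)c1
F5 | step 3 | methyl (2S)-2-[(benzyloxy)methyl]-8-methoxy-2,3-dihydro-1,4-benzodioxine-6-carboxylate | C1Oc2cc(C(=O)OC)cc(OC)c2O[C@H]1COCc1ccccc1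
F0 | step 6 | none | none
F0 | step 7 | none | none
F6 | step 10 | ethyl (2E)-3-[(2S,3S)-3-{4-[(tert-butyldimethylsilyl)oxy]-3-methoxyphenyl}-2-(hydroxymethyl)-8-methoxy-2,3-dihydro-1,4-benzodioxin-6-yl]prop-2-enoate | COc1cc([C@@H]2Oc3cc(/C=C/C(=O)OCC)cc(OC)c3O[C@H]2CO)ccc1O[Si](C)(C)C(C)(C)C
F7 | step 10 | (2E)-3-[(2S,3S)-3-{4-[(tert-butyldimethylsilyl)oxy]-3-methoxyphenyl}-2-(hydroxymethyl)-8-methoxy-2,3-dihydro-1,4-benzodioxin-6-yl]prop-2-en-1-ol | COc1cc([C@@H]2Oc3cc(/C=C/CO)cc(OC)c3O[C@H]2CO)ccc1O[Si](C)(C)C(C)(C)C
F8 | step 1 | diethyl 2-[2-bromo-6-methoxy-4-(methoxycarbonyl)phenoxy]propanedioate | CCOC(=O)C(Oc1c(Br)cc(C(=O)OC)cc1OC)C(=O)OCC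
A1 | alternative 1 | ethyl diazoacetate | CCOC(=O)C=[N+]=[N-]
A2 | alternative 1 | 4-(benzyloxy)-3-methoxybenzaldehyde | COc1cc(C=O)ccc1OCc1ccccc1
A3 | alternative 1 | ethyl (2R,3S)-3-[4-(benzyloxy)-3-methoxyphenyl]-2-[2-bromo-6-methoxy-4-(methoxycarbonyl)phenoxy]-3-hydroxypropanoate | COc1cc([C@H](O)[C@@H](Oc2c(Br)cc(C(=O)OC)cc2OC)C(=O)OCC)ccc1OCc1ccccc1
A4 | alternative 2 | 4-formyl-2-methoxyphenyl acetate | COc1cc(C=O)ccc1OC(C)=O
A5 | alternative 2 | methyl 4-(ethenyloxy)-3-methoxy-5-(methoxymethoxy)benzoate | COC(=O)c1cc(OC)c(OC=C)c(OCOC)c1
A6 | alternative 2 | methyl 4-{[2-(4-acetoxy-3-methoxyphenyl)oxetan-3-yl]oxy}-3-methoxy-5-(methoxymethoxy)benzoate, racemic, C7' epimers, drawn as one C8' enantiomer | COc1cc(C2OC[C@@H]2Oc2c(OC)cc(C(=O)OC)cc2OCOC)ccc1OC(C)=O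
A7 | alternative 3 | methyl (2E)-3-[4-(benzyloxy)-3-methoxyphenyl]prop-2-enoate | COc1cc(/C=C/C(=O)OC)ccc1OCc1ccccc1
A8 | alternative 3 | methyl (2R,3S)-3-[4-(benzyloxy)-3-methoxyphenyl]-2,3-dihydroxypropanoate | COc1cc([C@H](O)[C@@H](O)C(=O)OC)ccc1OCc1ccccc1
A9 | alternative 3 | 3-bromo-4-fluoro-5-methoxybenzaldehyde | COc1cc(C=O)cc(Br)c1F
A10 | alternative 3 | methyl (2R,3S)-3-[4-(benzyloxy)-3-methoxyphenyl]-6-formyl-8-methoxy-2,3-dihydro-1,4-benzodioxine-2-carboxylate | COc1cc([C@@H]2Oc3cc(C=O)cc(OC)c3O[C@H]2C(=O)OC)ccc1OCc1ccccc1
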